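## Structural features

Stenophyllol B (C42H32O9) is a resveratrol trimer in which three C6–C2–C6 units are fused into a hexacyclic core with eight free phenols. An indane, whose resorcinol ring is called ring A here (oxygens at C5 and C7), carries a 4-hydroxyphenyl group at C1, the benzo ring of a 2,3-dihydrobenzofuran (ring C, joined through benzofuran C4) at C2, and a methine, called Cα here, at C3. Cα bears a second 4-hydroxyphenyl group and the central resorcinol ring B; ring B is also bonded to benzofuran C3, so that indane C2, C3, Cα, two carbons of ring B, benzofuran C3, C3a and C4 form an eight-membered ring, and benzofuran C2 carries the third 4-hydroxyphenyl group. There are six stereocentres: indane C1, C2 and C3 (all-trans; 1S,2S,3R), Cα (R) next to C3, and benzofuran C3 and C2 (trans; 3R,2R); the first four are contiguous. The molecule is electron-rich throughout: the free phenols are air-sensitive, every diarylmethine can ionise under acid, and the O1–C2 bond is a 4-hydroxybenzyl ether, so all oxygens are carried as methyl ethers until the last step. The real difficulty is the medium ring with its two diarylmethine centres (Cα and benzofuran C3). It must be closed at one defined position although three dioxygenated arenes compete as nucleophiles, and the configuration must be relayed from the indane to these centres. The key step uses the 1,3,5-relationship of O–C7, O–C5 and the ring-fusion carbon C3a in ring A. This is the imprint of a 3,5,7-tricarbonyl chain, so ring A can be grown by an aldol closure of C4 onto C3a from a cyclopentanone that already holds C1, C2 and C3.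

## Logic of the disconnections

37 ⇒ 35. The O1–C2 bond of the dihydrobenzofuran and the eight O–methyl bonds are cut together. O1–C2 is a benzylic ether bond that forms readily from a 4-alkoxybenzyl cation and the ring C oxygen, so no separate differentiation of the two ring C oxygens is needed. This removes one ring and one stereocentre. The forward step must close the five-membered ring faster than the cation eliminates, place the C2 aryl group trans to the C3 substituent, and remove nine methyl groups without disturbing Cα.

35 ⇒ 34 ⇒ 33. After return to the ketone level (34), the Cα–ring B bond of the eight-membered ring is cut. Cα is a 4-methoxybenzylic carbon and the ring B carbon is ortho and para to methoxy groups, so the bond is a natural cation–arene bond. Closing the ring at Cα leaves no seven-membered alternative, and the ketone in 34 keeps the future benzofuran C3 epimerisable. The medium ring and the Cα stereocentre disappear. The forward step has to outrun proton loss from C3 and bimolecular alkylation, and has to deliver the arene to the correct face of the cation.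

33 ⇒ 32 + 10, and 32 ⇒ 31 ⇒ 30. The Cα–aryl bond is cut to an aldehyde and an aryl Grignard reagent, and the aldehyde is traced back to the protected hydroxymethyl group. This reduces the C3 side chain to the one-carbon handle that the key step product carries. The addition must select the aldehyde over the hindered aryl ketone, and C3 must stay trans while it is α to the aldehyde.

30 ⇒ 24 + 29. The bond between ring C and the future benzofuran C3 is cut between an aryl bromide and the α-carbon of a ketone. The whole third resveratrol unit then arrives as one piece, and the position on ring C is fixed by where the bromine sits. The forward step is an enolate arylation at a bromide flanked by two ortho substituents.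

29 ⇒ 25 + 26. The CH2–C(=O) bond of 29 is cut to a benzylic organomagnesium reagent and a nitrile, both made from commercial materials in one operation.

24 ⇒ 23 ⇒ 21 ⇒ 20 ⇒ 19. These are functional-group changes on the indane: O-methylation, loss of the C4 carboxyl carbon, and the C–Br bond on ring C. The C4 carboxyl is kept, tied up with the C5 oxygen, until after the bromination because its carbonyl deactivates ring A and leaves ring C as the only strongly activated arene. The bromination must be a mono-substitution ortho to the indanyl group, and the 7-hydroxyl must be capped beforehand.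

19 ⇒ 17. The C3a–C4 bond of ring A is cut, which opens the arene to a cyclopentanone carrying a masked 3,5-diketo acid on its α-carbon. All three stereocentres already stand on the five-membered ring, so the arene is grown onto a stereodefined carbocycle. The forward step must be a C-aldol and not an O-cyclisation, and must not disturb C3.

17 ⇒ 11 + 15. The bond between the future C7a and the side-chain carbonyl carbon is cut to a regiodefined enolate equivalent and an acyl donor. The enolate must be acylated on carbon, at one position only, and the acidic methylene of 15 must not quench it.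

15 ⇒ 14 ⇒ 12. The acyl donor is traced to the carboxylic acid and this to the commercial dioxinone by cutting the CH2–CO2H bond.

11 ⇒ 9 + 10. The bond between the future indane C1 and its aryl group is cut as a conjugate addition to an enone. The aryl group must enter anti to the neighbouring aryl substituent, and the enolate must be captured without loss of regiochemistry.

9 ⇒ 7 ⇒ 6. The enone is traced to the saturated ketone (dehydrogenation on the unsubstituted side), and the bond between the future indane C3 and its CH2O carbon is cut as an alkylation of a silyl enol ether. The alkyl group must enter trans to the aryl group.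

6 ⇒ 1 + 2. The bond between the future indane C2 and ring C is cut as a catalytic asymmetric conjugate addition. This step sets the absolute configuration of the whole route.

## Other disconnections considered

Alternative 1: The cut removes the three ring bonds C3a–C7a, C6–C7 and C4–C5 of ring C. The benzofuran arene and the dihydrofuran would then arise together from an acyclic diyne in which an ynol ether oxygen already links the two future furan carbons, plus an external alkoxyalkyne. The forward step is a rhodium- or ruthenium-catalysed (2+2+2) cycloaddition that would give A1. In its favour, a fully substituted arene is assembled with each substituent placed by the tether, two rings form at once, and the trans C2/C3 pair of the dihydrobenzofuran is fixed in an open-chain precursor before any ring exists. Against it, ynol ethers are fragile, the unsymmetrical alkyne partner can insert in two orientations, and A1 holds only the benzofuran part. The indane with three stereocentres would have to be built outward from the benzylic CH2O arm, with no ring to relay configuration from the remote dihydrofuran centres, and the eight-membered ring would still need a late cationic closure. Compared with the chosen plan, the alternative is the better one at benzofuran C3, which it sets early and independently of the medium ring, whereas the chosen route relies on equilibration there. It is weaker in the relay of absolute configuration to the indane and is unlikely to be shorter overall, because the cyclopentane would have to be annulated onto an electron-rich arene stepwise.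

Alternative 2: The cut is the indane C1–C2 bond. A diaryl carbene, generated by oxidation of a hydrazone and decomposed on the chiral dirhodium carboxylate Rh2(S-PTAD)4, would insert into the benzylic methylene C–H bond that becomes C2 and give A2. In its favour, ring A is bought as an arene, so there is no carboxyl carbon to shed; two stereocentres are set in one catalytic step; and the C3 ester is a ready one-carbon handle. Against it, the carbene can also attack the dimethoxyarene (cyclopropanation and ring expansion) or form an azine, the all-trans outcome depends on catalyst and substrate acting in the same sense, and the absolute configuration is set on an advanced intermediate. On step count to the indane it is the equal of the chosen plan or slightly better. On structure it is weaker for the later steps: A2 lacks the C4 carbonyl that the chosen plan uses to keep ring A inert during bromination of ring C, so the two dimethoxyarenes would be hard to tell apart. On mechanism the chosen aldol aromatisation creates no stereocentre and so has less to go wrong, while the insertion has to control two.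

Alternative 3: The cut removes benzofuran C3–C3a and O1–C2 in the last ring-forming step. The third resveratrol unit would be attached to ring B as an intact 4-methoxystilbene and joined to a phenolic ring C by one-electron oxidation (Ag2O, FeCl3 or an acridinium photocatalyst under air) to give A3. In its favour, it is the most convergent and most biomimetic plan: two bonds, two rings and two stereocentres form in one step, no palladium coupling or carbonyl reduction is needed, and on step economy it is clearly better than the chosen end-game. Against it, an eight-membered ring must close through a radical or radical-cation C–C coupling in competition with dimerisation; the resorcinol can couple at more than one carbon; the oxidant can also attack the other electron-rich rings; and the configuration at benzofuran C3 relative to the indane is fixed kinetically in the C–C coupling with nothing obvious to bias it. Both plans set benzofuran C2 trans to C3 by capture of a benzylic cation and are equal on that point. The chosen plan is stronger at benzofuran C3, which it places next to a ketone where it can be equilibrated, and in forming the medium ring through a closed-shell cation that has only one ring size open to it.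

Key step: step 8

Assumptions (remarks on the chemistry):
- Indane numbering is kept fixed through the route (C1 carries the 4-methoxyphenyl group, C2 ring C, C3 the one-carbon arm). Cα is the carbon on C3 that becomes the anisyl-bearing methine; "future benzofuran C3/C2" are the two carbons of the third resveratrol unit.
- The (R)-BINAP ligand in step 1 is taken to deliver the 3R adduct, by analogy with phenyl transfer to cyclopentenone; if the sense were opposite, the (S)-ligand would be used.
- In 34 the epimer at the future benzofuran C3 that carries the required configuration is taken to be the more stable one; this is argued under step 18 but is not proven.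

## Route

Step 1
Reactants: 1 cyclopent-2-en-1-one; 2 1-bromo-3,5-dimethoxybenzene
Product: 6 {[(3R)-3-(3,5-dimethoxyphenyl)cyclopent-1-en-1-yl]oxy}trimethylsilane, via aryllithium 3 (not isolated), via aryltitanium triisopropoxide 4 (not isolated), via titanium enolate 5 (not isolated)
Conditions: 2, n-BuLi, THF, −78 °C; ClTi(Oi-Pr)3, −78 → 0 °C; then 1, [Rh(OH)((R)-BINAP)]2 (3 mol% Rh), THF, 20 °C; LiOi-Pr, Me3SiCl, 0 °C
Reagents that add atoms: chlorotrimethylsilane, C[Si](C)(C)Cl
Why: Rhodium-catalysed asymmetric 1,4-addition of an aryltitanium reagent (Hayashi–Miyaura type); the aryl–rhodium–BINAP species adds to one face of the enone and sets C3 (future indane C2), the only stereocentre set by a catalyst. Capture of the titanium enolate as its silyl ether fixes the enolate regiochemistry for step 2.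

Step 2
Reactants: 6 {[(3R)-3-(3,5-dimethoxyphenyl)cyclopent-1-en-1-yl]oxy}trimethylsilane
Product: 7 (2R,3R)-2-[(benzyloxy)methyl]-3-(3,5-dimethoxyphenyl)cyclopentan-1-one
Conditions: BnOCH2Cl, ZnBr2 (10 mol%), CH2Cl2, 0 °C
Reagents that add atoms: benzyl chloromethyl ether, ClCOCc1ccccc1
Why: Lewis acid-catalysed alkylation of a silyl enol ether by an α-chloro ether (Mukaiyama-type, through the oxocarbenium ion); the bond can form only at the enol carbon, so there is no O-alkylation or regiochemical scrambling. The electrophile approaches anti to the neighbouring aryl group and gives the 2,3-trans ketone, which is also the more stable epimer.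

Step 3
Reactants: 7 (2R,3R)-2-[(benzyloxy)methyl]-3-(3,5-dimethoxyphenyl)cyclopentan-1-one
Product: 9 (4R,5R)-5-[(benzyloxy)methyl]-4-(3,5-dimethoxyphenyl)cyclopent-2-en-1-one, via silyl enol ether 8 (not isolated)
Conditions: LiN(i-Pr)2, Me3SiCl, THF, −78 °C; then Pd(OAc)2 (10 mol%), O2 (1 atm), DMSO, 25 °C
Reagents that add atoms: none
Why: Kinetic deprotonation at the unsubstituted α-methylene with silylation in the flask, then Saegusa–Ito dehydrosilylation (palladium enolate, β-hydride elimination) in its oxygen-coupled catalytic form. Enolisation away from C2 avoids β-elimination of the benzyloxy group, and neither stereocentre is touched.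

Step 4
Reactants: 9 (4R,5R)-5-[(benzyloxy)methyl]-4-(3,5-dimethoxyphenyl)cyclopent-2-en-1-one; 10 (4-methoxyphenyl)magnesium bromide
Product: 11 {[(3R,4R,5R)-5-[(benzyloxy)methyl]-4-(3,5-dimethoxyphenyl)-3-(4-methoxyphenyl)cyclopent-1-en-1-yl]oxy}trimethylsilane
Conditions: CuBr·SMe2 (10 mol%), Me3SiCl, THF, −78 °C
Reagents that add atoms: chlorotrimethylsilane, C[Si](C)(C)Cl
Why: Copper-catalysed conjugate addition of a Grignard reagent accelerated by Me3SiCl; the aryl group enters at C3 anti to the C4 aryl substituent, the usual substrate control in 4-substituted cyclopentenones, and sets the future indane C1. The enolate is captured as the silyl ether so that it can be released regiospecifically in step 7.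

Step 5
Reactants: 12 2,2,6-trimethyl-4H-1,3-dioxin-4-one
Product: 14 (2,2-dimethyl-4-oxo-4H-1,3-dioxin-6-yl)acetic acid, via lithium dienolate 13 (not isolated)
Conditions: LiN(i-Pr)2, THF, −78 °C; CO2 (gas); aq. HCl, 0 °C
Reagents that add atoms: carbon dioxide, O=C=O
Why: γ-Deprotonation of the vinylogous ester gives the dienolate, which is carboxylated at the exocyclic carbon (carboxylation of an extended enolate).

Step 6
Reactants: 14 (2,2-dimethyl-4-oxo-4H-1,3-dioxin-6-yl)acetic acid
Product: 15 6-[2-(1H-benzotriazol-1-yl)-2-oxoethyl]-2,2-dimethyl-4H-1,3-dioxin-4-one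
Conditions: 1H-benzotriazole (4 equiv), SOCl2 (1 equiv), CH2Cl2, 25 °C
Reagents that add atoms: 1H-benzotriazole, c1ccc2[nH]nnc2c1
Why: Activation of the acid as its N-acylbenzotriazole, a neutral, isolable acyl donor that transfers the acyl group to carbon of ketone enolates.

Step 7
Reactants: 11 {[(3R,4R,5R)-5-[(benzyloxy)methyl]-4-(3,5-dimethoxyphenyl)-3-(4-methoxyphenyl)cyclopent-1-en-1-yl]oxy}trimethylsilane; 15 6-[2-(1H-benzotriazol-1-yl)-2-oxoethyl]-2,2-dimethyl-4H-1,3-dioxin-4-one
Product: 17 6-{2-[(3R,4R,5R)-3-[(benzyloxy)methyl]-4-(3,5-dimethoxyphenyl)-5-(4-methoxyphenyl)-2-oxocyclopentyl]-2-oxoethyl}-2,2-dimethyl-4H-1,3-dioxin-4-one (C1 of the cyclopentyl ring enolisable), via lithium enolate 16 (not isolated)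
Conditions: MeLi, THF, 0 °C; LiN(SiMe3)2 (1.1 equiv), then 15, −78 → −20 °C; AcOH
Reagents that add atoms: none
Why: Si–O cleavage by MeLi releases the enolate at one position only, and crossed Claisen C-acylation with the N-acylbenzotriazole builds the 1,3-diketone. The extra amide base takes up the acidic proton of the product (or of the acyl donor), so the ring enolate is not consumed as a base, and the three stereocentres are not involved.

Step 8
Reactants: 17 6-{2-[(3R,4R,5R)-3-[(benzyloxy)methyl]-4-(3,5-dimethoxyphenyl)-5-(4-methoxyphenyl)-2-oxocyclopentyl]-2-oxoethyl}-2,2-dimethyl-4H-1,3-dioxin-4-one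
Product: 19 (1S,2R,3S)-3-[(benzyloxy)methyl]-2-(3,5-dimethoxyphenyl)-7-hydroxy-1-(4-methoxyphenyl)indane with a 2,2-dimethyl-1,3-dioxin-4-one ring fused at C4–C5 (carbonyl on C4 and ring oxygen on C5), via aldol adduct 18 (not isolated)
Conditions: Et3N (3 equiv), CH2Cl2, 25 °C
Reagents that add atoms: none
Why: Et3N deprotonates the tricarbonyl system; in the extended enolate that runs through the dioxinone the dioxinone α-carbon is nucleophilic and adds to the cyclopentanone carbonyl, forming the C3a–C4 bond and the tertiary aldol 18. Loss of water across C3a–C7a (E1cB through the remaining ketone) and enolisation of that ketone give the phenol, and aromatisation makes the sequence irreversible. The closest known reaction type is the amine-mediated aromatisation of diketo-dioxinones to isopropylidene-protected resorcylates, the laboratory counterpart of polyketide folding. The one ring formed is the six-membered carbocycle of ring A, closed in a 6-exo-trig aldol mode with the enolate double bond outside the new ring; no other six-membered carbon–carbon closure is open to the chain. No stereocentre is created; C1, C2 and C3 are carried through, and C3, which is α to a ketone only until the aldol step, already has the more stable trans arrangement to the C2 aryl group. The step needs C- rather than O-cyclisation and must avoid β-elimination of the benzyloxy group. A mild amine at room temperature leaves the dioxinone ring closed, so no acylketene or pyranone pathway opens. The acidic site is the 1,3-diketone, not C3–H, so the benzyloxymethyl arm is not expelled.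

Step 9
Reactants: 19 the 7-hydroxy benzodioxinone of step 8
Product: 20 (1S,2R,3S)-3-[(benzyloxy)methyl]-2-(3,5-dimethoxyphenyl)-7-methoxy-1-(4-methoxyphenyl)indane with the 2,2-dimethyl-1,3-dioxin-4-one ring fused at C4–C5
Conditions: MeI, K2CO3, acetone, 50 °C
Reagents that add atoms: iodomethane, CI
Why: Williamson O-methylation of the free phenol; with the hydroxyl capped, ring A is deactivated by the C4 carbonyl in step 10.

Step 10
Reactants: 20 the 7-methoxy benzodioxinone of step 9
Product: 21 (1S,2R,3S)-3-[(benzyloxy)methyl]-2-(2-bromo-3,5-dimethoxyphenyl)-7-methoxy-1-(4-methoxyphenyl)indane with the 2,2-dimethyl-1,3-dioxin-4-one ring fused at C4–C5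
Conditions: NBS (1.0 equiv), MeCN, 0 °C
Reagents that add atoms: N-bromosuccinimide, O=C1CCC(=O)N1Br
Why: Electrophilic aromatic bromination; ring C is the only arene activated by two methoxy groups and free of an acyl group, and it reacts ortho to the indanyl substituent and para to a methoxy group. The two such positions are equivalent, so one monobromide should result; the carbon brominated is the one that becomes benzofuran C3a.

Step 11
Reactants: 21 the bromide of step 10
Product: 23 (1S,2R,3S)-3-[(benzyloxy)methyl]-2-(2-bromo-3,5-dimethoxyphenyl)-7-methoxy-1-(4-methoxyphenyl)indan-5-ol, via salicylic acid 22 (not isolated)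
Conditions: KOH, dioxane–H2O, 80 °C; then AcOH to pH 4, 100 °C
Reagents that add atoms: none
Why: Hydroxide opens the isopropylidene ester-ketal to the salicylate, and the 2-hydroxy-4-methoxy-6-alkylbenzoic acid loses CO2 on warming in weak acid by ipso-protonation, as orsellinic-type acids do. The carboxyl is removed once it has done its work as a deactivating group in step 10.

Step 12
Reactants: 23 (1S,2R,3S)-3-[(benzyloxy)methyl]-2-(2-bromo-3,5-dimethoxyphenyl)-7-methoxy-1-(4-methoxyphenyl)indan-5-ol
Product: 24 (1S,2R,3S)-3-[(benzyloxy)methyl]-2-(2-bromo-3,5-dimethoxyphenyl)-5,7-dimethoxy-1-(4-methoxyphenyl)indane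
Conditions: MeI, K2CO3, acetone, 50 °C
Reagents that add atoms: iodomethane, CI
Why: Williamson O-methylation; all phenols now carry the same protecting group, removed together at the end.

Step 13
Reactants: 25 1-(chloromethyl)-3,5-dimethoxybenzene; 26 4-methoxybenzonitrile
Product: 29 2-(3,5-dimethoxyphenyl)-1-(4-methoxyphenyl)ethan-1-one, via benzylmagnesium chloride 27 (not isolated), via magnesium ketimide 28 (not isolated)
Conditions: Mg, Et2O, 0 °C; 26, Et2O–toluene, 40 °C; aq. HCl, 25 °C
Reagents that add atoms: water, O
Why: Addition of a benzylic Grignard reagent to a nitrile and hydrolysis of the ketimine, the classical deoxybenzoin synthesis.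

Step 14
Reactants: 24 (1S,2R,3S)-3-[(benzyloxy)methyl]-2-(2-bromo-3,5-dimethoxyphenyl)-5,7-dimethoxy-1-(4-methoxyphenyl)indane; 29 2-(3,5-dimethoxyphenyl)-1-(4-methoxyphenyl)ethan-1-one
Product: 30 (1S,2R,3S)-3-[(benzyloxy)methyl]-2-{2-[1-(3,5-dimethoxyphenyl)-2-(4-methoxyphenyl)-2-oxoethyl]-3,5-dimethoxyphenyl}-5,7-dimethoxy-1-(4-methoxyphenyl)indane (both epimers at the new methine)
Conditions: Pd2(dba)3 (2.5 mol%), XPhos (6 mol%), NaOt-Bu, toluene, 90 °C
Reagents that add atoms: none
Why: Palladium-catalysed α-arylation of a ketone: oxidative addition of the aryl bromide to zerovalent palladium, binding of the enolate, reductive elimination. The benzylic methylene of 29 is its only enolisable position; the new methine (future benzofuran C3) forms without control and is corrected in step 18.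

Step 15
Reactants: 30 the benzyl ether of step 14
Product: 31 (1S,2R,3S)-3-(hydroxymethyl)-2-{2-[1-(3,5-dimethoxyphenyl)-2-(4-methoxyphenyl)-2-oxoethyl]-3,5-dimethoxyphenyl}-5,7-dimethoxy-1-(4-methoxyphenyl)indane (both epimers at the methine)
Conditions: H2 (1 atm), Pd/C (10%), EtOAc, 25 °C
Reagents that add atoms: none
Why: Hydrogenolysis of the benzyl ether on palladium; the aryl ketone and the methyl ethers are inert under neutral conditions.

Step 16
Reactants: 31 the primary alcohol of step 15
Product: 32 (1S,2R,3S)-2-{2-[1-(3,5-dimethoxyphenyl)-2-(4-methoxyphenyl)-2-oxoethyl]-3,5-dimethoxyphenyl}-5,7-dimethoxy-1-(4-methoxyphenyl)indane-3-carbaldehyde (indane numbering kept; both epimers at the methine)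
Conditions: Dess–Martin periodinane, NaHCO3, CH2Cl2, 0 → 25 °C
Reagents that add atoms: none
Why: Dess–Martin oxidation of the primary alcohol; the buffered, non-basic medium keeps the α-stereocentre C3 in its more stable trans arrangement.

Step 17
Reactants: 32 the aldehyde of step 16; 10 (4-methoxyphenyl)magnesium bromide
Product: 33 (1S,2R,3S)-3-[hydroxy(4-methoxyphenyl)methyl]-2-{2-[1-(3,5-dimethoxyphenyl)-2-(4-methoxyphenyl)-2-oxoethyl]-3,5-dimethoxyphenyl}-5,7-dimethoxy-1-(4-methoxyphenyl)indane (mixture at the carbinol carbon Cα and at the methine)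
Conditions: THF, −78 °C; then H2O
Reagents that add atoms: none
Why: Grignard addition to the aldehyde, which at −78 °C is much faster than addition to the hindered, electron-rich aryl ketone. The carbinol configuration is irrelevant because this centre is ionised in step 18.

Step 18
Reactants: 33 the carbinol of step 17
Product: 34 the eight-membered-ring ketone: (1S,2S,3R)-5,7-dimethoxy-1-(4-methoxyphenyl)indane in which C3 carries Cα [(R); H and 4-methoxyphenyl] and C2 carries ring C; ring B (dimethoxy) links Cα to the methine on ring C [(R); H and 4-methoxybenzoyl]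
Conditions: TfOH (10 mol%), CH2Cl2–(CF3)2CHOH 4:1 (0.005 M), −20 °C; then DBU, toluene, 60 °C
Reagents that add atoms: none
Why: Intramolecular Friedel–Crafts alkylation: acid ionises the 4-methoxybenzylic alcohol and ring B captures the cation at the carbon ortho to its benzylic substituent, closing the eight-membered ring; closure onto ring A would give a four-membered ring and closure onto ring C a trans-fused bicyclo[3.3.0]octane. Cα is set here: the tethered arene can reach only one face of the cation in the conformer that turns the anisyl group away from the peri hydrogen at C4 (allylic 1,3-strain), and this gives the R configuration. DBU then equilibrates the methine α to the ketone toward the epimer whose aroyl group lies outside the medium ring, which is the required one.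

Step 19
Reactants: 34 the ketone of step 18
Product: 35 the corresponding alcohol: 34 with CH(OH)(4-methoxyphenyl) in place of the 4-methoxybenzoyl group (both carbinol epimers)
Conditions: NaBH4, THF–MeOH, 0 → 25 °C
Reagents that add atoms: none
Why: Hydride reduction of the aryl ketone; the configuration of the new carbinol does not matter because it is ionised in step 20.

Step 20
Reactants: 35 the alcohol of step 19
Product: 37 stenophyllol B, via octa-O-methyl ether 36 (not isolated)
Conditions: BBr3 (15 equiv), CH2Cl2, −78 → 25 °C; then H2O, 0 °C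
Reagents that add atoms: none
Why: BBr3 ionises the benzylic alcohol, the neighbouring methoxy oxygen of ring C closes the five-membered ring, and bromide removes the methyl group from the oxonium ion (demethylative cyclisation); the same reagent then cleaves the eight aryl methyl ethers. The C2 aryl group settles trans to the C3 substituent, the less hindered arrangement, and a cis isomer can correct itself because the benzylic C–O bond re-ionises under these conditions.

## Compound list

1 | cyclopent-2-en-1-one | O=C1C=CCC1 | starting material
2 | 1-bromo-3,5-dimethoxybenzene | COc1cc(Br)cc(OC)c1 | starting material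
3 | (3,5-dimethoxyphenyl)lithium | [Li]c1cc(OC)cc(OC)c1 | intermediate (not isolated)
4 | (3,5-dimethoxyphenyl)titanium triisopropoxide | CC(C)O[Ti](OC(C)C)(OC(C)C)c1cc(OC)cc(OC)c1 | intermediate (not isolated)
5 | (3R)-3-(3,5-dimethoxyphenyl)cyclopent-1-en-1-yl triisopropyl titanate (titanium enolate) | CC(C)O[Ti](OC(C)C)(OC(C)C)OC1=C[C@H](c2cc(OC)cc(OC)c2)CC1 | intermediate (not isolated)
6 | {[(3R)-3-(3,5-dimethoxyphenyl)cyclopent-1-en-1-yl]oxy}trimethylsilane | C[Si](C)(C)OC1=C[C@H](c2cc(OC)cc(OC)c2)CC1 | intermediate
7 | (2R,3R)-2-[(benzyloxy)methyl]-3-(3,5-dimethoxyphenyl)cyclopentan-1-one (trans) | O=C1[C@@H](COCc2ccccc2)[C@H](c2cc(OC)cc(OC)c2)CC1 | intermediate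
8 | {[(4R,5R)-5-[(benzyloxy)methyl]-4-(3,5-dimethoxyphenyl)cyclopent-1-en-1-yl]oxy}trimethylsilane | C[Si](C)(C)OC1=CC[C@@H](c2cc(OC)cc(OC)c2)[C@@H]1COCc1ccccc1 | intermediate (not isolated)
9 | (4R,5R)-5-[(benzyloxy)methyl]-4-(3,5-dimethoxyphenyl)cyclopent-2-en-1-one | O=C1C=C[C@@H](c2cc(OC)cc(OC)c2)[C@@H]1COCc1ccccc1 | intermediate
10 | (4-methoxyphenyl)magnesium bromide (commercial solution in THF) | COc1ccc([Mg]Br)cc1 | starting material
11 | {[(3R,4R,5R)-5-[(benzyloxy)methyl]-4-(3,5-dimethoxyphenyl)-3-(4-methoxyphenyl)cyclopent-1-en-1-yl]oxy}trimethylsilane (all-trans) | C[Si](C)(C)OC1=C[C@H](c2ccc(OC)cc2)[C@@H](c2cc(OC)cc(OC)c2)[C@@H]1COCc1ccccc1 | intermediate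
12 | 2,2,6-trimethyl-4H-1,3-dioxin-4-one | CC1=CC(=O)OC(C)(C)O1 | starting material
13 | lithium 2,2-dimethyl-6-methylidene-6H-1,3-dioxin-4-olate | C=C1C=C(O[Li])OC(C)(C)O1 | intermediate (not isolated)
14 | (2,2-dimethyl-4-oxo-4H-1,3-dioxin-6-yl)acetic acid | OC(=O)CC1=CC(=O)OC(C)(C)O1 | intermediate
15 | 6-[2-(1H-benzotriazol-1-yl)-2-oxoethyl]-2,2-dimethyl-4H-1,3-dioxin-4-one | O=C(CC1=CC(=O)OC(C)(C)O1)n1nnc2ccccc12 | intermediate
16 | lithium (3R,4R,5R)-5-[(benzyloxy)methyl]-4-(3,5-dimethoxyphenyl)-3-(4-methoxyphenyl)cyclopent-1-en-1-olate | [Li]OC1=C[C@H](c2ccc(OC)cc2)[C@@H](c2cc(OC)cc(OC)c2)[C@@H]1COCc1ccccc1 | intermediate (not isolated)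
17 | 6-{2-[(3R,4R,5R)-3-[(benzyloxy)methyl]-4-(3,5-dimethoxyphenyl)-5-(4-methoxyphenyl)-2-oxocyclopentyl]-2-oxoethyl}-2,2-dimethyl-4H-1,3-dioxin-4-one (key-step precursor) | COc1ccc([C@H]2C(C(=O)CC3=CC(=O)OC(C)(C)O3)C(=O)[C@@H](COCc3ccccc3)[C@@H]2c2cc(OC)cc(OC)c2)cc1 | intermediate
18 | aldol adduct of 17: dioxinone C5 bonded to the former cyclopentanone carbonyl carbon, now a tertiary carbinol (new centres not assigned) | COc1ccc([C@H]2C3C(=O)CC4=C(C(=O)OC(C)(C)O4)C3(O)[C@@H](COCc3ccccc3)[C@@H]2c2cc(OC)cc(OC)c2)cc1 | intermediate (not isolated)
19 | (1S,2R,3S)-3-[(benzyloxy)methyl]-2-(3,5-dimethoxyphenyl)-7-hydroxy-1-(4-methoxyphenyl)indane with a 2,2-dimethyl-1,3-dioxin-4-one ring fused at C4–C5 (key-step product) | COc1ccc([C@H]2c3c(O)cc4OC(C)(C)OC(=O)c4c3[C@@H](COCc3ccccc3)[C@@H]2c2cc(OC)cc(OC)c2)cc1 | intermediate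
20 | 7-O-methyl ether of 19 | COc1ccc([C@H]2c3c(OC)cc4OC(C)(C)OC(=O)c4c3[C@@H](COCc3ccccc3)[C@@H]2c2cc(OC)cc(OC)c2)cc1 | intermediate
21 | 20 with bromine on ring C ortho to the indanyl group: the 2-(2-bromo-3,5-dimethoxyphenyl) compound | COc1ccc([C@H]2c3c(OC)cc4OC(C)(C)OC(=O)c4c3[C@@H](COCc3ccccc3)[C@@H]2c2c(Br)c(OC)cc(OC)c2)cc1 | intermediate
22 | (1S,2R,3S)-3-[(benzyloxy)methyl]-2-(2-bromo-3,5-dimethoxyphenyl)-5-hydroxy-7-methoxy-1-(4-methoxyphenyl)indane-4-carboxylic acid | COc1ccc([C@H]2c3c(OC)cc(O)c(C(O)=O)c3[C@@H](COCc3ccccc3)[C@@H]2c2c(Br)c(OC)cc(OC)c2)cc1 | intermediate (not isolated)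
23 | (1S,2R,3S)-3-[(benzyloxy)methyl]-2-(2-bromo-3,5-dimethoxyphenyl)-7-methoxy-1-(4-methoxyphenyl)indan-5-ol | COc1ccc([C@H]2c3c(OC)cc(O)cc3[C@@H](COCc3ccccc3)[C@@H]2c2c(Br)c(OC)cc(OC)c2)cc1 | intermediate
24 | (1S,2R,3S)-3-[(benzyloxy)methyl]-2-(2-bromo-3,5-dimethoxyphenyl)-5,7-dimethoxy-1-(4-methoxyphenyl)indane | COc1ccc([C@H]2c3c(OC)cc(OC)cc3[C@@H](COCc3ccccc3)[C@@H]2c2c(Br)c(OC)cc(OC)c2)cc1 | intermediate
25 | 1-(chloromethyl)-3,5-dimethoxybenzene | COc1cc(CCl)cc(OC)c1 | starting material
26 | 4-methoxybenzonitrile | COc1ccc(C#N)cc1 | starting material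
27 | (3,5-dimethoxybenzyl)magnesium chloride | COc1cc(C[Mg]Cl)cc(OC)c1 | intermediate (not isolated)
28 | N-chloromagnesio imine of 2-(3,5-dimethoxyphenyl)-1-(4-methoxyphenyl)ethan-1-one | COc1ccc(cc1)C(=N[Mg]Cl)Cc1cc(OC)cc(OC)c1 | intermediate (not isolated)
29 | 2-(3,5-dimethoxyphenyl)-1-(4-methoxyphenyl)ethan-1-one | COc1ccc(cc1)C(=O)Cc1cc(OC)cc(OC)c1 | intermediate
30 | (1S,2R,3S)-3-[(benzyloxy)methyl]-2-{2-[1-(3,5-dimethoxyphenyl)-2-(4-methoxyphenyl)-2-oxoethyl]-3,5-dimethoxyphenyl}-5,7-dimethoxy-1-(4-methoxyphenyl)indane (epimers at the methine) | COc1ccc([C@H]2c3c(OC)cc(OC)cc3[C@@H](COCc3ccccc3)[C@@H]2c2c(C(c3cc(OC)cc(OC)c3)C(=O)c3ccc(OC)cc3)c(OC)cc(OC)c2)cc1 | intermediate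
31 | 3-(hydroxymethyl) analogue of 30 | COc1ccc([C@H]2c3c(OC)cc(OC)cc3[C@@H](CO)[C@@H]2c2c(C(c3cc(OC)cc(OC)c3)C(=O)c3ccc(OC)cc3)c(OC)cc(OC)c2)cc1 | intermediate
32 | 3-formyl analogue of 30 (indane-3-carbaldehyde, 1S,2R,3S) | COc1ccc([C@H]2c3c(OC)cc(OC)cc3[C@@H](C=O)[C@@H]2c2c(C(c3cc(OC)cc(OC)c3)C(=O)c3ccc(OC)cc3)c(OC)cc(OC)c2)cc1 | intermediate
33 | 3-[hydroxy(4-methoxyphenyl)methyl] analogue of 30 (1S,2R,3S; epimers at Cα and at the methine) | COc1ccc([C@H]2c3c(OC)cc(OC)cc3[C@@H](C(O)c3ccc(OC)cc3)[C@@H]2c2c(C(c3cc(OC)cc(OC)c3)C(=O)c3ccc(OC)cc3)c(OC)cc(OC)c2)cc1 | intermediate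
34 | eight-membered-ring ketone (indane 1S,2S,3R; Cα R; aroyl-bearing methine R), all oxygens as methyl ethers | COc1ccc([C@H]2c3c(OC)cc(OC)cc3[C@H]3[C@H](c4ccc(OC)cc4)c4c(OC)cc(OC)cc4[C@@H](C(=O)c4ccc(OC)cc4)c4c(OC)cc(OC)cc4[C@H]23)cc1 | intermediate
35 | alcohol from 34: CH(OH)(4-methoxyphenyl) in place of the aroyl group (both carbinol epimers) | COc1ccc([C@H]2c3c(OC)cc(OC)cc3[C@H]3[C@H](c4ccc(OC)cc4)c4c(OC)cc(OC)cc4[C@@H](C(O)c4ccc(OC)cc4)c4c(OC)cc(OC)cc4[C@H]23)cc1 | intermediate
36 | octa-O-methyl stenophyllol B | COc1ccc([C@H]2c3c(OC)cc(OC)cc3[C@H]3[C@H](c4ccc(OC)cc4)c4c(OC)cc(OC)cc4[C@@H]4c5c(cc(OC)cc5[C@H]23)O[C@H]4c2ccc(OC)cc2)cc1 | intermediate (not isolated)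
37 | stenophyllol B (indane 1S,2S,3R; Cα R; benzofuran 2R,3R) | Oc1ccc([C@H]2c3c(O)cc(O)cc3[C@H]3[C@H](c4ccc(O)cc4)c4c(O)cc(O)cc4[C@@H]4c5c(cc(O)cc5[C@H]23)O[C@H]4c2ccc(O)cc2)cc1 | target

## Step count and risks

Total step count: 20 (steps 5, 6 and 13 prepare the two side components).
Longest linear sequence: 17 steps (1–4, 7–12, 14–20).

Least certain steps:

Step 8 (key step). The cyclopentanone carbonyl is hindered and partly enolised as a 1,3-diketone, so the aldol closure may be slow. Attack of the enol oxygen on the dioxinone (pyranone formation) or expulsion of benzyl alcohol from C3 could then take over. The fallback sets out from 17. It is heated with tert-butanol in toluene at 110 °C, which opens the dioxinone thermally and transfers the acyl fragment to the alcohol, giving tert-butyl 5-[(3R,4R,5R)-3-[(benzyloxy)methyl]-4-(3,5-dimethoxyphenyl)-5-(4-methoxyphenyl)-2-oxocyclopentyl]-3,5-dioxopentanoate F1. This open triketo ester has a freely rotating, more nucleophilic methylene and should undergo the classical tricarbonyl aldol aromatisation with KOAc in methanol to tert-butyl (1S,2R,3S)-3-[(benzyloxy)methyl]-2-(3,5-dimethoxyphenyl)-5,7-dihydroxy-1-(4-methoxyphenyl)indane-4-carboxylate F2. Trifluoroacetic acid, trifluoroacetic anhydride and acetone then cleave the ester and re-form the isopropylidene ring, which returns the route to 19.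

Step 7. The methylene of 15 is doubly activated, so proton transfer to the lithium enolate, or acylation on oxygen, may compete with C-acylation. The fallback sets out from 11, which is hydrolysed with aqueous citric acid in THF to (2R,3R,4S)-2-[(benzyloxy)methyl]-3-(3,5-dimethoxyphenyl)-4-(4-methoxyphenyl)cyclopentan-1-one F3. F3 is then acylated with 15 under soft enolisation (MgBr2·OEt2, i-Pr2NEt, CH2Cl2, 25 °C). All proton transfers are reversible under these conditions, and the magnesium chelate of the 1,3-diketone draws the equilibrium to the C-acylated product at the unsubstituted α-carbon. This returns to 17.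

Step 14. Oxidative addition and reductive elimination at a bromide with two ortho substituents may be slow, so that reduction of the C–Br bond or decomposition of the catalyst wins. The fallback sets out from 24 and builds the same carbon skeleton by organolithium chemistry:
- Bromine–lithium exchange (t-BuLi, THF, −78 °C) gives the aryllithium derived from 24 F4, which adds to 3,5-dimethoxybenzaldehyde to give the diarylmethanol F5.
- Dess–Martin oxidation gives the diaryl ketone F6.
- Corey–Chaykovsky methylenation (Me3S+ I−, n-BuLi) gives the 2,2-diaryloxirane F7.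
- Meinwald rearrangement with ZnI2 gives the diarylacetaldehyde F8.
- Addition of 10 gives the 1,2,2-triarylethanol F9, and a second Dess–Martin oxidation returns the route to 30.

Step 18. The cation may lose the proton at C3 to give the styrene. Re-protonation would scramble C3, and the cis isomer could close a five-membered ring onto ring C; bimolecular alkylation is a further risk. The fallback sets out from 32 and closes the same bond at the acyl level, where C3 cannot be lost through an alkene:
- Pinnick oxidation (NaClO2, NaH2PO4, 2-methylbut-2-ene) gives the indane-3-carboxylic acid F10.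
- P2O5–MeSO3H at 25 °C effects intramolecular Friedel–Crafts acylation onto ring B to the eight-membered-ring diketone F11.
- The organocerium reagent made from 10 and CeCl3 adds to the ring ketone (the aroyl ketone is protected as its enolate) to give the tertiary alcohol F12.
- Ionic hydrogenation (Et3SiH, CF3CO2H, CH2Cl2, 0 °C) delivers hydride to the diaryl cation from the open face, and DBU equilibration returns the route to 34.

Step 20. The benzylic cation may eliminate toward a triarylethylene before the ring C oxygen captures it. The ring closure could then be incomplete during the demethylation, or benzofuran C3 could be scrambled. The fallback sets out from 34 and forms the furan first, then reduces it. BBr3 in CH2Cl2 demethylates 34, and the liberated ortho phenol condenses with the aryl ketone to give the aromatic benzofuran, 2,3-didehydrostenophyllol B F13. Ionic hydrogenation of the 2,3-diarylbenzofuran (Et3SiH, CF3CO2H) then gives the trans-2,3-dihydrobenzofuran, which arrives at 37. This fallback also resets benzofuran C3 if the equilibration in step 18 were to favour the wrong epimer.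

## Further compounds

F1 | step 8 | tert-butyl 5-[(3R,4R,5R)-3-[(benzyloxy)methyl]-4-(3,5-dimethoxyphenyl)-5-(4-methoxyphenyl)-2-oxocyclopentyl]-3,5-dioxopentanoate | COc1ccc([C@H]2C(C(=O)CC(=O)CC(=O)OC(C)(C)C)C(=O)[C@@H](COCc3ccccc3)[C@@H]2c2cc(OC)cc(OC)c2)cc1
F2 | step 8 | tert-butyl (1S,2R,3S)-3-[(benzyloxy)methyl]-2-(3,5-dimethoxyphenyl)-5,7-dihydroxy-1-(4-methoxyphenyl)indane-4-carboxylate | COc1ccc([C@H]2c3c(O)cc(O)c(C(=O)OC(C)(C)C)c3[C@@H](COCc3ccccc3)[C@@H]2c2cc(OC)cc(OC)c2)cc1
F3 | step 7 | (2R,3R,4S)-2-[(benzyloxy)methyl]-3-(3,5-dimethoxyphenyl)-4-(4-methoxyphenyl)cyclopentan-1-one | O=C1C[C@H](c2ccc(OC)cc2)[C@@H](c2cc(OC)cc(OC)c2)[C@@H]1COCc1ccccc1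
F4 | step 14 | aryllithium derived from 24 (lithium in place of bromine) | COc1ccc([C@H]2c3c(OC)cc(OC)cc3[C@@H](COCc3ccccc3)[C@@H]2c2c([Li])c(OC)cc(OC)c2)cc1
F5 | step 14 | (1S,2R,3S)-3-[(benzyloxy)methyl]-2-{2-[(3,5-dimethoxyphenyl)(hydroxy)methyl]-3,5-dimethoxyphenyl}-5,7-dimethoxy-1-(4-methoxyphenyl)indane | COc1ccc([C@H]2c3c(OC)cc(OC)cc3[C@@H](COCc3ccccc3)[C@@H]2c2c(C(O)c3cc(OC)cc(OC)c3)c(OC)cc(OC)c2)cc1
F6 | step 14 | {2-[(1S,2R,3S)-3-[(benzyloxy)methyl]-5,7-dimethoxy-1-(4-methoxyphenyl)indan-2-yl]-4,6-dimethoxyphenyl}(3,5-dimethoxyphenyl)methanone | COc1ccc([C@H]2c3c(OC)cc(OC)cc3[C@@H](COCc3ccccc3)[C@@H]2c2c(C(=O)c3cc(OC)cc(OC)c3)c(OC)cc(OC)c2)cc1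
F7 | step 14 | (1S,2R,3S)-3-[(benzyloxy)methyl]-2-{2-[2-(3,5-dimethoxyphenyl)oxiran-2-yl]-3,5-dimethoxyphenyl}-5,7-dimethoxy-1-(4-methoxyphenyl)indane | COc1ccc([C@H]2c3c(OC)cc(OC)cc3[C@@H](COCc3ccccc3)[C@@H]2c2c(C3(CO3)c3cc(OC)cc(OC)c3)c(OC)cc(OC)c2)cc1
F8 | step 14 | 2-{2-[(1S,2R,3S)-3-[(benzyloxy)methyl]-5,7-dimethoxy-1-(4-methoxyphenyl)indan-2-yl]-4,6-dimethoxyphenyl}-2-(3,5-dimethoxyphenyl)acetaldehyde | COc1ccc([C@H]2c3c(OC)cc(OC)cc3[C@@H](COCc3ccccc3)[C@@H]2c2c(C(C=O)c3cc(OC)cc(OC)c3)c(OC)cc(OC)c2)cc1
F9 | step 14 | 2-{2-[(1S,2R,3S)-3-[(benzyloxy)methyl]-5,7-dimethoxy-1-(4-methoxyphenyl)indan-2-yl]-4,6-dimethoxyphenyl}-2-(3,5-dimethoxyphenyl)-1-(4-methoxyphenyl)ethan-1-ol | COc1ccc([C@H]2c3c(OC)cc(OC)cc3[C@@H](COCc3ccccc3)[C@@H]2c2c(C(c3cc(OC)cc(OC)c3)C(O)c3ccc(OC)cc3)c(OC)cc(OC)c2)cc1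
F10 | step 18 | (1S,2R,3S)-2-{2-[1-(3,5-dimethoxyphenyl)-2-(4-methoxyphenyl)-2-oxoethyl]-3,5-dimethoxyphenyl}-5,7-dimethoxy-1-(4-methoxyphenyl)indane-3-carboxylic acid | COc1ccc([C@H]2c3c(OC)cc(OC)cc3[C@@H](C(O)=O)[C@@H]2c2c(C(c3cc(OC)cc(OC)c3)C(=O)c3ccc(OC)cc3)c(OC)cc(OC)c2)cc1
F11 | step 18 | eight-membered-ring diketone: 34 with C=O in place of Cα(H)(4-methoxyphenyl) (aroyl-bearing methine not assigned) | COc1ccc([C@H]2c3c(OC)cc(OC)cc3[C@H]3C(=O)c4c(OC)cc(OC)cc4C(C(=O)c4ccc(OC)cc4)c4c(OC)cc(OC)cc4[C@H]23)cc1
F12 | step 18 | tertiary alcohol: 34 with Cα(OH)(4-methoxyphenyl) (new centres not assigned) | COc1ccc([C@H]2c3c(OC)cc(OC)cc3[C@H]3C(O)(c4ccc(OC)cc4)c4c(OC)cc(OC)cc4C(C(=O)c4ccc(OC)cc4)c4c(OC)cc(OC)cc4[C@H]23)cc1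
F13 | step 20 | 2,3-didehydrostenophyllol B (aromatic benzofuran; indane 1S,2S,3R; Cα R) | Oc1ccc([C@H]2c3c(O)cc(O)cc3[C@H]3[C@H](c4ccc(O)cc4)c4c(O)cc(O)cc4-c4c5c(cc(O)cc5[C@H]23)oc4-c2ccc(O)cc2)cc1
A1 | alternative 1 | trans-4-{[(tert-butyldimethylsilyl)oxy]methyl}-3-(3,5-dimethoxyphenyl)-6-ethoxy-2-(4-methoxyphenyl)-2,3-dihydrobenzofuran | COc1cc(OC)cc(c1)[C@@H]1c2c(cc(OCC)cc2CO[Si](C)(C)C(C)(C)C)O[C@H]1c1ccc(OC)cc1
A2 | alternative 2 | methyl all-trans-2-(3,5-dimethoxyphenyl)-5-methoxy-1-(4-methoxyphenyl)-7-[(triisopropylsilyl)oxy]indane-3-carboxylate | COc1ccc([C@H]2c3c(O[Si](C(C)C)(C(C)C)C(C)C)cc(OC)cc3[C@@H](C(=O)OC)[C@@H]2c2cc(OC)cc(OC)c2)cc1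
A3 | alternative 3 | hepta-O-methyl stenophyllol B with the free hydroxyl at benzofuran C6 | COc1ccc([C@H]2c3c(OC)cc(OC)cc3[C@H]3[C@H](c4ccc(OC)cc4)c4c(OC)cc(OC)cc4[C@@H]4c5c(cc(O)cc5[C@H]23)O[C@H]4c2ccc(OC)cc2)cc1
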